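**Retrosynthetic overview**

1. Numbering (cembrane): C1 carries the isopropyl group, C4 the diene methyl, C7 the acetate, C8 the methyl and the lactone oxygen, C12 the lactone carbonyl C20. The last step makes the C4–C5 bond by one-pot hydroboration/B-alkyl Suzuki–Miyaura closure of the open-chain iodide 29; it closes the 14-membered carbocycle (and the 13-membered ring through the ester) and gives the target itself.
2. Feature used: C5 is the terminal carbon of the vinyl group on the acetoxy carbon C7 (CH2=CH–CH(OAc)), so 9-BBN makes it a primary C–B nucleophile. C4 is the iodine-bearing end of the C1=C2–C3=C4 diene. Both chains hang from C8 and C12 of the seven-membered enoate lactone ring (O–C20(=O)–C12=C11–C10–C9–C8), which is closed beforehand.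
3. Seven-membered lactone (first ring): intramolecular Horner–Wadsworth–Emmons reaction (C11=C12) of a tertiary phosphonoacetate; the diene chain is attached before that by alkylation of the phosphonate (C12–C13).
4. C7/C8: Sharpless epoxidation of allylic alcohol 18, then Payne rearrangement/sulfonium ylide homologation (inversion at C7, C5 added) to the anti vinyl diol 21.
5. Diene fragment 14: syn carbocupration of an ynoate (C1=C2) and hydrozirconation–iodination of a methyl enyne (C3=C4). Order of ring formation: lactone (step 19), then macrocycle (step 20).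

Key step: step 20

Remark: TBS = tert-butyldimethylsilyl (TBSO = its ether oxygen); silyl ethers 1 and 15 are taken as catalogue compounds (otherwise each is one silylation of but-3-yn-1-ol or pent-4-yn-1-ol with TBSCl/imidazole).

**Route**

Step 1
Reactants: 1 tert-butyl(but-3-yn-1-yloxy)dimethylsilane
Product: 3 methyl 5-(TBSO)pent-2-ynoate, via lithium acetylide 2 (not isolated)
Conditions: n-BuLi, THF, −78 °C; ClCO2Me, −78 → 0 °C
Reagents that add atoms: methyl chloroformate COC(=O)Cl
Why: Deprotonation of the terminal alkyne and C-acylation of the lithium acetylide by the chloroformate is the standard route to 2-alkynoates; no stereocenter is formed.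

Step 2
Reactants: 3 methyl 5-(TBSO)pent-2-ynoate
Product: 5 methyl (2E)-3-[2-(TBSO)ethyl]-4-methylpent-2-enoate, via alkenylcopper 4 (not isolated)
Conditions: i-PrMgCl, CuI, THF, −40 → −78 °C; aq. NH4Cl, −78 °C
Reagents that add atoms: isopropylmagnesium chloride CC(C)[Mg]Cl
Why: Conjugate addition of the isopropylcopper reagent to the ynoate (carbocupration) is a syn addition, so protonation of 4 at −78 °C with retention should leave isopropyl trans and the silyloxyethyl chain cis to the ester, which is the C1=C2 geometry of the target.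

Step 3
Reactants: 5 methyl (2E)-3-[2-(TBSO)ethyl]-4-methylpent-2-enoate
Product: 6 (2E)-3-[2-(TBSO)ethyl]-4-methylpent-2-en-1-ol
Conditions: i-Bu2AlH, CH2Cl2, −78 °C; aq. potassium sodium tartrate
Reagents that add atoms: none
Why: 1,2-Reduction of the conjugated ester by i-Bu2AlH should stop at the allylic alcohol and leave the alkene geometry and the silyl ether untouched.

Step 4
Reactants: 6 (2E)-3-[2-(TBSO)ethyl]-4-methylpent-2-en-1-ol
Product: 7 (2E)-3-[2-(TBSO)ethyl]-4-methylpent-2-enal
Conditions: MnO2, CH2Cl2, rt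
Reagents that add atoms: none
Why: MnO2 oxidizes allylic alcohols selectively to enals under neutral conditions, so the trisubstituted double bond should keep its geometry.

Step 5
Reactants: 7 (2E)-3-[2-(TBSO)ethyl]-4-methylpent-2-enal
Product: 8 tert-butyl{[(3E)-6,6-dibromo-3-(propan-2-yl)hexa-3,5-dien-1-yl]oxy}dimethylsilane
Conditions: CBr4, PPh3, Zn, CH2Cl2, rt; then 7, 0 °C → rt
Reagents that add atoms: carbon tetrabromide BrC(Br)(Br)Br
Why: First stage of the Corey–Fuchs homologation, in which the dibromomethylene ylide formed from PPh3, CBr4 and zinc olefinates the enal under nearly neutral conditions.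

Step 6
Reactants: 8 tert-butyl{[(3E)-6,6-dibromo-3-(propan-2-yl)hexa-3,5-dien-1-yl]oxy}dimethylsilane
Product: 10 tert-butyldimethyl{[(3E)-3-(propan-2-yl)hept-3-en-5-yn-1-yl]oxy}silane, via lithium enynide 9 (not isolated)
Conditions: n-BuLi (2.1 equiv), THF, −78 °C; MeI, −78 °C → rt
Reagents that add atoms: iodomethane CI
Why: Second stage of the Corey–Fuchs sequence: bromine–lithium exchange, 1,2-shift of the carbenoid and deprotonation give acetylide 9, which iodomethane C-methylates; the existing double bond is not involved.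

Step 7
Reactants: 10 tert-butyldimethyl{[(3E)-3-(propan-2-yl)hept-3-en-5-yn-1-yl]oxy}silane
Product: 12 tert-butyl{[(3E,5E)-6-iodo-3-(propan-2-yl)hepta-3,5-dien-1-yl]oxy}dimethylsilane, via alkenylzirconocene 11 (not isolated)
Conditions: Cp2Zr(H)Cl, THF, rt → 40 °C; I2, 0 °C
Reagents that add atoms: iodine II
Why: Hydrozirconation with the Schwartz reagent is a syn addition that, after equilibration, should place zirconium on the less hindered alkyne carbon next to the methyl group and away from the alkenyl substituent, and iodinolysis of the C–Zr bond with retention then gives iodine trans to C2, the geometry needed at C4.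

Step 8
Reactants: 12 tert-butyl{[(3E,5E)-6-iodo-3-(propan-2-yl)hepta-3,5-dien-1-yl]oxy}dimethylsilane
Product: 13 (3E,5E)-6-iodo-3-(propan-2-yl)hepta-3,5-dien-1-ol
Conditions: HF·pyridine, pyridine, THF, 0 °C → rt
Reagents that add atoms: none
Why: Fluoride-driven cleavage of the primary silyl ether (Si–F bond formation) should leave the alkenyl iodide untouched.

Step 9
Reactants: 13 (3E,5E)-6-iodo-3-(propan-2-yl)hepta-3,5-dien-1-ol
Product: 14 (2E,4E)-2,7-diiodo-5-(propan-2-yl)hepta-2,4-diene
Conditions: I2, PPh3, imidazole, CH2Cl2, 0 °C → rt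
Reagents that add atoms: iodine II
Why: Appel-type iodination through the alkoxyphosphonium salt converts the primary alcohol to the iodide by SN2 displacement, and the alkenyl iodide does not react.

Step 10
Reactants: 15 tert-butyldimethyl(pent-4-yn-1-yloxy)silane
Product: 18 (2E)-6-(TBSO)-3-methylhex-2-en-1-ol, via alkenylalane 16 (not isolated), via lithium alanate 17 (not isolated)
Conditions: Me3Al, Cp2ZrCl2 (cat.), CH2Cl2, 0 °C → rt; n-BuLi, THF, −78 °C; (CH2O)n, −78 °C → rt
Reagents that add atoms: trimethylaluminium C[Al](C)C; paraformaldehyde (formaldehyde unit) C=O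
Why: Zirconium-catalysed carboalumination (Negishi) adds methyl and aluminium syn and regioselectively across the terminal alkyne, and the alanate made with n-BuLi is hydroxymethylated by formaldehyde with retention, which should give the (E)-trisubstituted allylic alcohol.

Step 11
Reactants: 18 (2E)-6-(TBSO)-3-methylhex-2-en-1-ol
Product: 19 [(2S,3S)-3-[3-(TBSO)propyl]-3-methyloxiran-2-yl]methanol
Conditions: Ti(Oi-Pr)4 (10 mol%), L-(+)-diethyl tartrate (12 mol%), t-BuOOH, 4 Å MS, CH2Cl2, −20 °C
Reagents that add atoms: tert-butyl hydroperoxide CC(C)(C)OO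
Why: Sharpless asymmetric epoxidation: the allylic hydroxyl binds the titanium tartrate catalyst and, with L-(+)-diethyl tartrate, oxygen should be delivered to the face that gives the (2S,3S)-epoxide, which sets the configuration of the C8–O bond.

Step 12
Reactants: 19 [(2S,3S)-3-[3-(TBSO)propyl]-3-methyloxiran-2-yl]methanol
Product: 21 (3R,4S)-7-(TBSO)-4-methylhept-1-ene-3,4-diol, via terminal epoxide 20 (not isolated)
Conditions: Me3S+ I−, n-BuLi, THF, −10 °C; then 19, −10 °C → rt
Reagents that add atoms: trimethylsulfonium iodide C[S+](C)C.[I-]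
Why: Under the basic conditions the epoxy alkoxide equilibrates by Payne rearrangement with terminal epoxide 20 (inversion at C7, C8 untouched), and dimethylsulfonium methylide should open only this unhindered epoxide at CH2 and then lose dimethyl sulfide by elimination (the known one-carbon homologation of epoxides to allylic alcohols), giving the anti vinyl diol with C5 in place.

Step 13
Reactants: 21 (3R,4S)-7-(TBSO)-4-methylhept-1-ene-3,4-diol
Product: 22 (3R,4S)-7-(TBSO)-4-hydroxy-4-methylhept-1-en-3-yl acetate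
Conditions: Ac2O, pyridine, DMAP (cat.), CH2Cl2, 0 °C
Reagents that add atoms: acetic anhydride CC(=O)OC(C)=O
Why: DMAP-catalysed acylation at 0 °C should be selective for the secondary allylic hydroxyl over the hindered tertiary one; this is the acetate of the target and it serves as its own protecting group.

Step 14
Reactants: 22 (3R,4S)-7-(TBSO)-4-hydroxy-4-methylhept-1-en-3-yl acetate
Product: 23 (3R,4S)-3-acetoxy-7-(TBSO)-4-methylhept-1-en-4-yl bromoacetate
Conditions: BrCH2COBr, pyridine, CH2Cl2, 0 °C → rt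
Reagents that add atoms: bromoacetyl bromide BrCC(Br)=O
Why: The small, very reactive acid bromide should acylate the tertiary alcohol in the presence of pyridine (acylation of a hindered alcohol by an acyl bromide), installing the future lactone C8–O–C20 unit.

Step 15
Reactants: 23 (3R,4S)-3-acetoxy-7-(TBSO)-4-methylhept-1-en-4-yl bromoacetate
Product: 24 (3R,4S)-3-acetoxy-7-(TBSO)-4-methylhept-1-en-4-yl (diethoxyphosphoryl)acetate
Conditions: P(OEt)3 (neat), 90 °C
Reagents that add atoms: triethyl phosphite CCOP(OCC)OCC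
Why: Michaelis–Arbuzov reaction: SN2 attack of the phosphite on the primary α-bromo ester and dealkylation of the phosphonium salt by bromide give the phosphonoacetate.

Step 16
Reactants: 24 (3R,4S)-3-acetoxy-7-(TBSO)-4-methylhept-1-en-4-yl (diethoxyphosphoryl)acetate; 14 (2E,4E)-2,7-diiodo-5-(propan-2-yl)hepta-2,4-diene
Product: 26 (3R,4S)-3-acetoxy-7-(TBSO)-4-methylhept-1-en-4-yl (5E,7E)-2-(diethoxyphosphoryl)-8-iodo-5-(propan-2-yl)nona-5,7-dienoate (both C2 epimers), via sodium phosphonate 25 (not isolated)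
Conditions: NaH, DMF, 0 °C; then 14, 0 → 40 °C
Reagents that add atoms: none
Why: SN2 alkylation of the stabilized phosphonoacetate anion 25 by the primary iodide of 14 (the alkenyl iodide is inert) forms the C12–C13 bond, and the new center at C12 is irrelevant because it becomes sp2 in step 19.

Step 17
Reactants: 26 (3R,4S)-3-acetoxy-7-(TBSO)-4-methylhept-1-en-4-yl (5E,7E)-2-(diethoxyphosphoryl)-8-iodo-5-(propan-2-yl)nona-5,7-dienoate
Product: 27 (3R,4S)-3-acetoxy-7-hydroxy-4-methylhept-1-en-4-yl (5E,7E)-2-(diethoxyphosphoryl)-8-iodo-5-(propan-2-yl)nona-5,7-dienoate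
Conditions: HF·pyridine, pyridine, THF, 0 °C → rt
Reagents that add atoms: none
Why: Buffered fluoride desilylation should remove only the primary silyl ether, since acetate, tertiary ester, phosphonate and alkenyl iodide are stable to it.

Step 18
Reactants: 27 (3R,4S)-3-acetoxy-7-hydroxy-4-methylhept-1-en-4-yl (5E,7E)-2-(diethoxyphosphoryl)-8-iodo-5-(propan-2-yl)nona-5,7-dienoate
Product: 28 (3R,4S)-3-acetoxy-4-methyl-7-oxohept-1-en-4-yl (5E,7E)-2-(diethoxyphosphoryl)-8-iodo-5-(propan-2-yl)nona-5,7-dienoate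
Conditions: Dess–Martin periodinane, CH2Cl2, rt
Reagents that add atoms: none
Why: Dess–Martin oxidation should convert the primary alcohol to the aldehyde under neutral conditions without touching the iodo-diene or the esters.

Step 19
Reactants: 28 (3R,4S)-3-acetoxy-4-methyl-7-oxohept-1-en-4-yl (5E,7E)-2-(diethoxyphosphoryl)-8-iodo-5-(propan-2-yl)nona-5,7-dienoate
Product: 29 (1R)-1-[(7S)-3-[(3E,5E)-6-iodo-3-(propan-2-yl)hepta-3,5-dien-1-yl]-7-methyl-2-oxo-2,5,6,7-tetrahydrooxepin-7-yl]prop-2-en-1-yl acetate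
Conditions: LiCl, DBU, MeCN, 1 mM, rt (slow addition of 28)
Reagents that add atoms: none
Why: Intramolecular Horner–Wadsworth–Emmons reaction under mild LiCl/amine conditions at high dilution should close the seven-membered lactone by forming C11=C12; the ring allows only the (Z)-enoate, and the fully substituted C8 favours cyclization over dimerization.

Step 20
Reactants: 29 (1R)-1-[(7S)-3-[(3E,5E)-6-iodo-3-(propan-2-yl)hepta-3,5-dien-1-yl]-7-methyl-2-oxo-2,5,6,7-tetrahydrooxepin-7-yl]prop-2-en-1-yl acetate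
Product: 31 target (1S,2R,5E,7E,11Z)-1,5-dimethyl-16-oxo-8-(propan-2-yl)-15-oxabicyclo[9.3.2]hexadeca-5,7,11-trien-2-yl acetate, via alkylborane 30 (not isolated)
Conditions: 9-BBN, THF, 0 °C → rt; H2O; then slow addition to Pd(dppf)Cl2 (20 mol%), AsPh3 (40 mol%), Cs2CO3, DMF/THF/H2O, 50 °C, 1 mM
Reagents that add atoms: none
Why: 9-BBN should hydroborate only the monosubstituted vinyl group (the iodo-diene and the ring enoate are trisubstituted) and place boron on the terminal carbon C5 to give primary borane 30; zerovalent palladium then inserts into the alkenyl C4–I bond, the base-activated B-alkyl group transmetalates and reductive elimination forms the C4–C5 bond with retention of the (E)-geometry at C4. The closest known reaction type is the intramolecular B-alkyl Suzuki–Miyaura macrocyclization. The 14-membered carbocycle closes end to end by reductive elimination from a macrocyclic alkyl(alkenyl)palladium species, and the same bond closes the 13-membered ring that runs through the lactone ester. No stereocenter is formed: C7 and C8 come unchanged from 21, and both diene double bonds keep the geometry set in steps 2 and 7. The step needs chemoselectivity and ring closure instead of oligomerization: the first is secured by the substitution pattern (one terminal alkene, one C–I bond), the second by slow addition of 30 to the catalyst at millimolar concentration and by the seven-membered lactone, which holds the two chains on C8 and C12 on the same flank of a rigid enoate. Fast reductive elimination with dppf and AsPh3 should outrun β-hydride elimination, and Cs2CO3 at 50 °C should leave the hindered acetate and the lactone intact.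

**Compound list**

1 | tert-butyl(but-3-yn-1-yloxy)dimethylsilane | C#CCCO[Si](C)(C)C(C)(C)C | starting material
2 | [4-(tert-butyldimethylsilyloxy)but-1-yn-1-yl]lithium | [Li]C#CCCO[Si](C)(C)C(C)(C)C | intermediate
3 | methyl 5-(tert-butyldimethylsilyloxy)pent-2-ynoate | COC(=O)C#CCCO[Si](C)(C)C(C)(C)C | intermediate
4 | methyl (2Z)-3-[2-(tert-butyldimethylsilyloxy)ethyl]-2-cuprio-4-methylpent-2-enoate (alkenylcopper adduct, Cu cis to isopropyl) | COC(=O)/C([Cu])=C(/C(C)C)CCO[Si](C)(C)C(C)(C)C | intermediate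
5 | methyl (2E)-3-[2-(tert-butyldimethylsilyloxy)ethyl]-4-methylpent-2-enoate | COC(=O)/C=C(/C(C)C)CCO[Si](C)(C)C(C)(C)C | intermediate
6 | (2E)-3-[2-(tert-butyldimethylsilyloxy)ethyl]-4-methylpent-2-en-1-ol | OC/C=C(/C(C)C)CCO[Si](C)(C)C(C)(C)C | intermediate
7 | (2E)-3-[2-(tert-butyldimethylsilyloxy)ethyl]-4-methylpent-2-enal | O=C/C=C(/C(C)C)CCO[Si](C)(C)C(C)(C)C | intermediate
8 | tert-butyl{[(3E)-6,6-dibromo-3-(propan-2-yl)hexa-3,5-dien-1-yl]oxy}dimethylsilane | BrC(Br)=C/C=C(/C(C)C)CCO[Si](C)(C)C(C)(C)C | intermediate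
9 | [(3E)-6-(tert-butyldimethylsilyloxy)-4-(propan-2-yl)hex-3-en-1-yn-1-yl]lithium | [Li]C#C/C=C(/C(C)C)CCO[Si](C)(C)C(C)(C)C | intermediate
10 | tert-butyldimethyl{[(3E)-3-(propan-2-yl)hept-3-en-5-yn-1-yl]oxy}silane | CC#C/C=C(/C(C)C)CCO[Si](C)(C)C(C)(C)C | intermediate
11 | chlorobis(cyclopentadienyl)[(2E,4E)-7-(tert-butyldimethylsilyloxy)-5-(propan-2-yl)hepta-2,4-dien-2-yl]zirconium | C/C(=C\C=C(\C(C)C)CCO[Si](C)(C)C(C)(C)C)[Zr](Cl)(C1C=CC=C1)C1C=CC=C1 | intermediate
12 | tert-butyl{[(3E,5E)-6-iodo-3-(propan-2-yl)hepta-3,5-dien-1-yl]oxy}dimethylsilane | C/C(I)=C\C=C(\C(C)C)CCO[Si](C)(C)C(C)(C)C | intermediate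
13 | (3E,5E)-6-iodo-3-(propan-2-yl)hepta-3,5-dien-1-ol | C/C(I)=C\C=C(\C(C)C)CCO | intermediate
14 | (2E,4E)-2,7-diiodo-5-(propan-2-yl)hepta-2,4-diene | C/C(I)=C\C=C(\C(C)C)CCI | intermediate
15 | tert-butyldimethyl(pent-4-yn-1-yloxy)silane | C#CCCCO[Si](C)(C)C(C)(C)C | starting material
16 | [(1E)-5-(tert-butyldimethylsilyloxy)-2-methylpent-1-en-1-yl]dimethylalumane | C[Al](C)/C=C(\C)CCCO[Si](C)(C)C(C)(C)C | intermediate
17 | lithium butyl[(1E)-5-(tert-butyldimethylsilyloxy)-2-methylpent-1-en-1-yl]dimethylaluminate | [Li+].CCCC[Al-](C)(C)/C=C(\C)CCCO[Si](C)(C)C(C)(C)C | intermediate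
18 | (2E)-6-(tert-butyldimethylsilyloxy)-3-methylhex-2-en-1-ol | OC/C=C(\C)CCCO[Si](C)(C)C(C)(C)C | intermediate
19 | [(2S,3S)-3-[3-(tert-butyldimethylsilyloxy)propyl]-3-methyloxiran-2-yl]methanol | OC[C@@H]1O[C@@]1(C)CCCO[Si](C)(C)C(C)(C)C | intermediate
20 | (2S)-5-(tert-butyldimethylsilyloxy)-2-[(2R)-oxiran-2-yl]pentan-2-ol (present as its lithium alkoxide) | C1O[C@H]1[C@@](C)(O)CCCO[Si](C)(C)C(C)(C)C | intermediate
21 | (3R,4S)-7-(tert-butyldimethylsilyloxy)-4-methylhept-1-ene-3,4-diol | C=C[C@@H](O)[C@@](C)(O)CCCO[Si](C)(C)C(C)(C)C | intermediate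
22 | (3R,4S)-7-(tert-butyldimethylsilyloxy)-4-hydroxy-4-methylhept-1-en-3-yl acetate | C=C[C@@H](OC(C)=O)[C@@](C)(O)CCCO[Si](C)(C)C(C)(C)C | intermediate
23 | (3R,4S)-3-acetoxy-7-(tert-butyldimethylsilyloxy)-4-methylhept-1-en-4-yl bromoacetate | C=C[C@@H](OC(C)=O)[C@@](C)(OC(=O)CBr)CCCO[Si](C)(C)C(C)(C)C | intermediate
24 | (3R,4S)-3-acetoxy-7-(tert-butyldimethylsilyloxy)-4-methylhept-1-en-4-yl (diethoxyphosphoryl)acetate | C=C[C@@H](OC(C)=O)[C@@](C)(OC(=O)CP(=O)(OCC)OCC)CCCO[Si](C)(C)C(C)(C)C | intermediate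
25 | sodium salt of 24 (phosphonate-stabilized carbanion) | [Na+].C=C[C@@H](OC(C)=O)[C@@](C)(OC(=O)[CH-]P(=O)(OCC)OCC)CCCO[Si](C)(C)C(C)(C)C | intermediate
26 | (3R,4S)-3-acetoxy-7-(tert-butyldimethylsilyloxy)-4-methylhept-1-en-4-yl (5E,7E)-2-(diethoxyphosphoryl)-8-iodo-5-(propan-2-yl)nona-5,7-dienoate (both C2 epimers) | C=C[C@@H](OC(C)=O)[C@@](C)(OC(=O)C(CC/C(C(C)C)=C\C=C(/C)I)P(=O)(OCC)OCC)CCCO[Si](C)(C)C(C)(C)C | intermediate
27 | (3R,4S)-3-acetoxy-7-hydroxy-4-methylhept-1-en-4-yl (5E,7E)-2-(diethoxyphosphoryl)-8-iodo-5-(propan-2-yl)nona-5,7-dienoate | C=C[C@@H](OC(C)=O)[C@@](C)(OC(=O)C(CC/C(C(C)C)=C\C=C(/C)I)P(=O)(OCC)OCC)CCCO | intermediate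
28 | (3R,4S)-3-acetoxy-4-methyl-7-oxohept-1-en-4-yl (5E,7E)-2-(diethoxyphosphoryl)-8-iodo-5-(propan-2-yl)nona-5,7-dienoate | C=C[C@@H](OC(C)=O)[C@@](C)(OC(=O)C(CC/C(C(C)C)=C\C=C(/C)I)P(=O)(OCC)OCC)CCC=O | intermediate
29 | (1R)-1-[(7S)-3-[(3E,5E)-6-iodo-3-(propan-2-yl)hepta-3,5-dien-1-yl]-7-methyl-2-oxo-2,5,6,7-tetrahydrooxepin-7-yl]prop-2-en-1-yl acetate | CC(=O)O[C@H](C=C)[C@]1(C)CCC=C(CC/C(C(C)C)=C\C=C(/C)I)C(=O)O1 | intermediate
30 | (1R)-3-(9-borabicyclo[3.3.1]nonan-9-yl)-1-[(7S)-3-[(3E,5E)-6-iodo-3-(propan-2-yl)hepta-3,5-dien-1-yl]-7-methyl-2-oxo-2,5,6,7-tetrahydrooxepin-7-yl]propyl acetate | CC(=O)O[C@H](CCB1C2CCCC1CCC2)[C@]1(C)CCC=C(CC/C(C(C)C)=C\C=C(/C)I)C(=O)O1 | intermediate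
31 | CNP0291129.1, (1S,2R,5E,7E,11Z)-1,5-dimethyl-16-oxo-8-(propan-2-yl)-15-oxabicyclo[9.3.2]hexadeca-5,7,11-trien-2-yl acetate | CC(=O)O[C@@H]1CC/C(C)=C/C=C(/C(C)C)CCC2=CCC[C@]1(C)OC2=O | target

**Step count and risks**

Total step count: 20. Longest linear sequence: 14 steps (steps 1–9, then 16–20); the second branch (steps 10–15) joins at step 16.

Steps most likely to fail:

Step 20 (macrocyclization). What may go wrong: intermolecular coupling outruns the slow transmetalation of the hindered borane so that oligomers form, the borane is lost by protodeboronation, or the acetate is hydrolysed by the aqueous base. Fallback, from 29 back to 31: K2CO3 in MeOH at 0 °C removes the acetate to give the allylic alcohol (7S)-7-[(1R)-1-hydroxyprop-2-en-1-yl]-3-[(3E,5E)-6-iodo-3-(propan-2-yl)hepta-3,5-dien-1-yl]-7-methyl-6,7-dihydrooxepin-2(5H)-one F1. An intramolecular Heck reaction under ligand-free phase-transfer conditions (Pd(OAc)2, Bu4NCl, NaHCO3, DMF, 60 °C, high dilution) joins C4 to the terminal carbon C5; β-hydride elimination towards the carbinol carbon and tautomerization give the macrocyclic ketone (1S,5E,7E,11Z)-1,5-dimethyl-8-(propan-2-yl)-15-oxabicyclo[9.3.2]hexadeca-5,7,11-triene-2,16-dione F2, with the diene geometry again carried by the iodide. Corey–Bakshi–Shibata reduction with the (S)-methyl oxazaborolidine and BH3·SMe2 (large quaternary C8 against small CH2) should give the (7R)-alcohol (1S,2R,5E,7E,11Z)-2-hydroxy-1,5-dimethyl-8-(propan-2-yl)-15-oxabicyclo[9.3.2]hexadeca-5,7,11-trien-16-one F3, and Ac2O/DMAP gives 31.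

Step 19 (seven-membered lactone by intramolecular olefination). What may go wrong: head-to-tail dimerization to the diolide or self-condensation of the aldehyde outruns the slow closure of a medium ring through a tertiary ester. Fallback, from 18 back to 29: the ring is closed at the C8–O bond instead, after the alkene has been made intermolecularly.
- Sharpless epoxidation of 18 with D-(−)-diethyl tartrate gives the enantiomeric epoxy alcohol [(2R,3R)-3-[3-(TBSO)propyl]-3-methyloxiran-2-yl]methanol F4.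
- Parikh–Doering oxidation gives (2S,3R)-3-[3-(TBSO)propyl]-3-methyloxirane-2-carbaldehyde F5, and Wittig methylenation with Ph3P=CH2 gives the vinyl epoxide tert-butyldimethyl{3-[(2R,3R)-2-methyl-3-vinyloxiran-2-yl]propoxy}silane F6.
- Bu4NF frees 3-[(2R,3R)-2-methyl-3-vinyloxiran-2-yl]propan-1-ol F7, and Dess–Martin oxidation gives 3-[(2R,3R)-2-methyl-3-vinyloxiran-2-yl]propanal F8.
- In parallel, methyl bis(2,2,2-trifluoroethyl)phosphonoacetate is alkylated with 14 (NaH, DMF) to methyl (5E,7E)-2-[bis(2,2,2-trifluoroethoxy)phosphoryl]-8-iodo-5-(propan-2-yl)nona-5,7-dienoate F9.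
- Still–Gennari olefination of F8 with F9 (KN(SiMe3)2, 18-crown-6, THF, −78 °C) should give the (Z)-enoate methyl (2Z,5E,7E)-8-iodo-2-{3-[(2R,3R)-2-methyl-3-vinyloxiran-2-yl]propylidene}-5-(propan-2-yl)nona-5,7-dienoate F10, and LiOH gives the acid (2Z,5E,7E)-8-iodo-2-{3-[(2R,3R)-2-methyl-3-vinyloxiran-2-yl]propylidene}-5-(propan-2-yl)nona-5,7-dienoic acid F11.
- Camphorsulfonic acid in CH2Cl2 lets the carboxyl group open the epoxide at the tertiary carbon C8 with inversion (7-exo), which should give the hydroxy lactone F1 described above with the (7R,8S) configuration; Ac2O/pyridine then gives 29.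

Step 12 (Payne rearrangement/ylide homologation). What may go wrong: the Payne equilibrium of a 3,3-disubstituted epoxy alcohol lies on the side of the internal epoxide, so trapping by the ylide may be slow, and attack on the internal epoxide or oxetane formation may compete. Fallback, from 19 back to 21: Parikh–Doering oxidation (SO3·pyridine, DMSO, Et3N) gives (2R,3S)-3-[3-(TBSO)propyl]-3-methyloxirane-2-carbaldehyde F12, and Wittig methylenation gives the vinyl epoxide tert-butyldimethyl{3-[(2S,3S)-2-methyl-3-vinyloxiran-2-yl]propoxy}silane F13. Hydroxide (KOH, DMSO/H2O, 80 °C) then opens the epoxide by SN2 at the secondary, allylic carbon C7 with inversion, while the tertiary carbon C8 is not attacked under basic conditions; this gives 21 with the same (3R,4S) configuration.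

**Further compounds**

F1 | step 20 | (7S)-7-[(1R)-1-hydroxyprop-2-en-1-yl]-3-[(3E,5E)-6-iodo-3-(propan-2-yl)hepta-3,5-dien-1-yl]-7-methyl-6,7-dihydrooxepin-2(5H)-one | O[C@H](C=C)[C@]1(C)CCC=C(CC/C(C(C)C)=C\C=C(/C)I)C(=O)O1
F2 | step 20 | (1S,5E,7E,11Z)-1,5-dimethyl-8-(propan-2-yl)-15-oxabicyclo[9.3.2]hexadeca-5,7,11-triene-2,16-dione | O=C1CC/C(C)=C/C=C(/C(C)C)CCC2=CCC[C@]1(C)OC2=O
F3 | step 20 | (1S,2R,5E,7E,11Z)-2-hydroxy-1,5-dimethyl-8-(propan-2-yl)-15-oxabicyclo[9.3.2]hexadeca-5,7,11-trien-16-one | O[C@@H]1CC/C(C)=C/C=C(/C(C)C)CCC2=CCC[C@]1(C)OC2=O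
F4 | step 19 | [(2R,3R)-3-[3-(tert-butyldimethylsilyloxy)propyl]-3-methyloxiran-2-yl]methanol | OC[C@H]1O[C@]1(C)CCCO[Si](C)(C)C(C)(C)C
F5 | step 19 | (2S,3R)-3-[3-(tert-butyldimethylsilyloxy)propyl]-3-methyloxirane-2-carbaldehyde | O=C[C@H]1O[C@]1(C)CCCO[Si](C)(C)C(C)(C)C
F6 | step 19 | tert-butyldimethyl{3-[(2R,3R)-2-methyl-3-vinyloxiran-2-yl]propoxy}silane | C=C[C@H]1O[C@]1(C)CCCO[Si](C)(C)C(C)(C)C
F7 | step 19 | 3-[(2R,3R)-2-methyl-3-vinyloxiran-2-yl]propan-1-ol | C=C[C@H]1O[C@]1(C)CCCO
F8 | step 19 | 3-[(2R,3R)-2-methyl-3-vinyloxiran-2-yl]propanal | C=C[C@H]1O[C@]1(C)CCC=O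
F9 | step 19 | methyl (5E,7E)-2-[bis(2,2,2-trifluoroethoxy)phosphoryl]-8-iodo-5-(propan-2-yl)nona-5,7-dienoate | COC(=O)C(CC/C(C(C)C)=C\C=C(/C)I)P(=O)(OCC(F)(F)F)OCC(F)(F)F
F10 | step 19 | methyl (2Z,5E,7E)-8-iodo-2-{3-[(2R,3R)-2-methyl-3-vinyloxiran-2-yl]propylidene}-5-(propan-2-yl)nona-5,7-dienoate | COC(=O)/C(CC/C(C(C)C)=C\C=C(/C)I)=C\CC[C@@]1(C)O[C@@H]1C=C
F11 | step 19 | (2Z,5E,7E)-8-iodo-2-{3-[(2R,3R)-2-methyl-3-vinyloxiran-2-yl]propylidene}-5-(propan-2-yl)nona-5,7-dienoic acid | OC(=O)/C(CC/C(C(C)C)=C\C=C(/C)I)=C\CC[C@@]1(C)O[C@@H]1C=C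
F12 | step 12 | (2R,3S)-3-[3-(tert-butyldimethylsilyloxy)propyl]-3-methyloxirane-2-carbaldehyde | O=C[C@@H]1O[C@@]1(C)CCCO[Si](C)(C)C(C)(C)C
F13 | step 12 | tert-butyldimethyl{3-[(2S,3S)-2-methyl-3-vinyloxiran-2-yl]propoxy}silane | C=C[C@@H]1O[C@@]1(C)CCCO[Si](C)(C)C(C)(C)C
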